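The data were generated by integration with constants of no real substance, noise included.

Violet cannot hold more J than its G allows: at one G per J that is 65.0% of the X charged, and G is the limiting reagent there, with cG at 13 mM against cX at 20 mM.

| setting | violet | ochre | zeta | gamma | beta |
|---|---|---|---|---|---|
| X | 20 mM | 20 mM | 20 mM | 20 mM | 20 mM |
| G | 13 mM | 20 mM | 26.0 mM | 26.0 mM | 26.0 mM |
| temperature | 48 °C | 75 °C | 85 °C | 35 °C | 60 °C |
| remark | run made earlier | run made earlier |  |  |  |
| time |  |  | 4.0 h | 4.0 h | 4.0 h |

- violet (time / h: J / %): 8.00: 42.8; 15.0: 40.6; 25.0: 41.0; 30.0: 42.2
- ochre (time / h: J / %): 2.00: 55.7; 4.00: 56.7; 6.00: 57.8; 8.00: 56.9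

(scatter of a reading: 1 percentage point)

- the best flask by amount of J, in percent of the X charged; "all alike" if 1.5 percentage points covers them all (zeta / gamma / beta / all alike)
- amount of J at the end, in percent of the X charged, zeta
- amount of J at the end, in percent of the X charged, gamma
- amount of J at the end, in percent of the X charged, beta

- the numbers in the tables scatter with a standard deviation of 1 percentage point

Violet stays flat near 41.7%, and I read that plateau as the end of its 13 mM of G, not as an equilibrium. So each G consumed there gave 64.1% of a J. Ochre, charged with 20 mM of each, stays near 56.8%, which on the same reading is a share of 56.8%, lower at 75 °C than at 48 °C. So part of the G goes elsewhere. Ochre differs from violet in its G charge as well as its temperature, so putting the lower share on the temperature is my assumption.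

But the new flasks carry cG at 26.0 mM over cX at 20 mM, so X is limiting now, and if one X goes with each G, I reckon J at the end as the share times the X reacted. A straight line through the two readings gives 60.8% for beta, 54.1% for zeta, and 67.6% for gamma: this is the J share, J formed per X reacted.

Beta and zeta, both hotter than violet, I take as finished, so I commit to beta over zeta. But the turnovers in gamma are bounded from one side: violet was flat by 8.00 h, and gamma gets half that time at 35 °C, colder than violet. So gamma may stand below its share, and the reading to take there is the X left.

The forecast, unlike my reckoning, says 66% for zeta, 63% for gamma, 66% for beta and all alike: “I expect it is close to equilibrium, so all alike”.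

    X → D (k = 1.30 × 10⁻⁷ s⁻¹, Ea = 104 kJ mol⁻¹)
    X + G → J (k = 0.00430 L mol⁻¹ s⁻¹, Ea = 64.0 kJ mol⁻¹)
    X + G → Q (k = 0.00200 L mol⁻¹ s⁻¹, Ea = 73.0 kJ mol⁻¹)
    (constants at 35 °C)

Zeta gives 56.2%, gamma 51.7% and beta 61.7%, so the best is beta. In gamma the half-life of X by the J step at the asked time is 4.1 h, about the 4.0 h of the run, and 24.1% of the X stands unreacted then. The share applied to the X reacted gives 51.3%, and gamma holds 51.7%. The neighbour like gamma but with cG at 65 mM has 1.2% of its X left at the same time; the share gives 66.8%, and that flask holds 67.4%.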